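## Structural features

The target is a 4-hydroxy-5-methylcoumarin bonded through its C3 to C1 of a 1,4a,5,6,7,7a-hexahydrocyclopenta[c]pyran: a dihydropyran (O2, C1, C7a, C4a, C4, C3) cis-fused along C4a–C7a to a cyclopentane (C4a, C5, C6, C7, C7a). C3=C4 is a tetrasubstituted enol ether with a methyl group on C4 and a 3-methylbut-2-enoyl ketone on C3, so O2 sits on the α-carbon of a cross-conjugated dienone. There are four stereocentres, (1R,4aS,7S,7aR): C1, C7a and C7 are contiguous and C4a adjoins C7a. H4a and H7a are cis, the C7 methyl lies on the face of these two hydrogens, and the coumarinyl group on C1 is trans to the C7a–C7 bond (H1 trans to H7a). Fragile points are the C1–O2 bond (C1 is the β-carbon of a latent 3-alkylidenechromane-2,4-dione, so the free hydroxycoumarin can open the pyran by retro-oxa-Michael reaction), the γ-acidic H4a, the dienone as Michael acceptor, and the acidic, chelating 4-hydroxyl group. The real difficulty is the C1–C7a–C7 array: two centres must be set relative to the only purchasable one (C7), at a position crowded by the peri-methylated coumarin and without a polar handle on the carbocycle. The key step uses the fact that C1 carries both O2 and the coumarin C3, so C1–O2 can arrive as the C=O of a coumarin-3-carbaldehyde while C7a, C4a, C4 and C3 arrive as a 1,3-diene; the cycloadduct alkene C4=C4a is then one prototropic shift from the C3=C4 enol ether.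

## Logic of the disconnections

22 ⇒ 21. The O–H of the coumarin is traced back to an O–CH3 bond. The free hydroxycoumarin is acidic, chelates Lewis acids and makes C1–O2 ionisable, so it is masked until the last step; a methyl ether is the one mask that cannot ionise under the Lewis acid of the key step. The forward step must be an SN2 dealkylation that spares the dienone.

21 ⇒ 19 (through 20). The C4a–H bond and the C3=C4 position are cut back to a C4=C4a alkene with H on C3, and the 3-methylbut-2-enoyl ketone back to a tertiary propargylic alcohol. This removes the Michael acceptor, the C4a stereocentre and the enol ether in one move. The forward step needs a 1,3-oxygen transposition that leaves the ring ether alone, followed by an isomerisation under thermodynamic control that must favour the cis ring fusion.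

19 ⇒ 18. The O–H of the carbinol is traced to an O–Si bond. A silyl ether is needed because a free or lightly protected tertiary propargylic oxygen would bind or be ionised by the Lewis acid of the key step.

18 ⇒ 13 + 17. C1–C7a and O2–C3 are cut in a retro-oxa-Diels–Alder sense. This splits the molecule into two fragments of similar size, removes the pyran ring and three stereocentres, and leaves C7 as the only stereocentre to be bought. The configurations were re-derived and are mutually consistent: (1R,3S,7S,7aR) for 18, (S,E) for 13, (1R,4aS,7S,7aR) for 22, so no structure needs correcting. Two design changes are made. The silyl group on the tertiary oxygen is tert-butyldimethylsilyl rather than trimethylsilyl, because the propargylic C–O bond of the dienyne is activated towards ionisation and a hindered, weakly basic silyl ether resists both the Lewis acid and chromatography. The 4-O-methyl group is kept because an allyl or benzyl vinylogous ester would be cleaved by a chelating Lewis acid. The forward step must be chemoselective for C=O, regioselective (C1 to C7a), anti to the C7 methyl and exo for the aryl group.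

17 ⇒ 16 ⇒ 14. The C4–OCH3 bond is cut to a C4–Cl bond, then C3–CHO and C4–Cl are cut together back to the hydroxycoumarin. Formylating and O-methylating the hydroxycoumarin directly would give O/C-alkylation mixtures of an enolised tricarbonyl; chloroformylation followed by addition–elimination avoids this. The forward steps need a chloride that is displaced faster than the lactone is opened.

13 ⇒ 10 + 12, and 12 ⇒ 11. The C3–C(sp) bond is cut, giving an (E)-alkenyl iodide and a terminal alkyne that already carries the silyl ether. Pre-silylating the small alkyne keeps an acid-sensitive dienynol out of the route. The coupling must retain the alkene geometry.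

10 ⇒ 8 (through 9), and 8 ⇒ 7. The C4–CH3 and C3–I bonds are cut back to a terminal alkyne. Syn-carbometallation is the most reliable way to fix the trisubstituted (E)-alkene whose geometry later places the alkynyl group "outside" on the diene. The alkyne must be free for this step, hence the prior removal of the C–Si cap.

7 ⇒ 6. The ring alkene C7a=C4a is cut by retro-ring-closing metathesis. The tether fixes the alkene position next to the C7 stereocentre, which enolate chemistry of 3-methylcyclopentanone could not do. A terminal alkyne would divert the catalyst into ene–yne metathesis, so the alkyne is carried silyl-capped through this step.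

6 ⇒ 5 ⇒ 4 ⇒ 3. The C4a=CH2 bond is cut (methylenation), the ketone is reduced in the retrosynthetic sense to the carbinol, and the C4a–C4 bond is cut (acetylide addition). Each forward step is a standard carbonyl operation on a substrate with only one reactive site.

3 ⇒ 1 (through 2). The aldehyde is traced to the trisubstituted alkene of the terpene. The stereocentre comes from the chiral pool, and the forward step needs only the rate difference between a trisubstituted and a monosubstituted alkene towards ozone.

## Other disconnections considered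

Alternative 1: The cut is C4a–C7a together with a temporary C1–C4 bond. In the forward sense a triplet sensitiser such as thioxanthone would promote the intramolecular [2+2] cycloaddition of the tethered diene A2 (styrene-type alkene C7a=C1 on the coumarin, enone-type alkene C4=C4a bearing the methoxyoxalyl group) to the bicyclo[3.2.0]heptane A1. The C1–C4 bond would then be opened as a donor–acceptor cyclobutane, with the keto oxygen closing onto C1 to give the dihydropyran, and the ester would be converted into the isobutenyl ketone.
- In its favour: the cyclopentane and the cis C4a–C7a fusion are fixed by the geometry of the [3.2.0] system. On this point it is better than the chosen plan, which sets C4a only by a late equilibration. The 5-exo first bond of a 1,6-diene is dependable.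
- Against it here: the coumarin C3=C4 bond is itself a triplet [2+2] chromophore. Both alkenes can isomerise under energy transfer, so the 1,4-diradical closure and not the alkene geometry decides C1 and C4. The single C7 methyl must control the face. The ring expansion ionises C1, so its configuration is set again at that stage and the photochemical control of C1 is not used. The ester-to-ketone change adds steps with an over-addition risk.
- Comparison: structurally it is stronger at C4a and no stronger at C1. Mechanistically it exchanges one chemoselectivity question (C=O versus alkene under Lewis acid) for another (which alkene is excited). In step economy it is worse: A2 is a long linear substrate and three to four steps follow A1, against a convergent union in the chosen plan.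

Alternative 2: The cut is C3–C(=O) and C(=O)–CH. The ketene acetal triflate A4, made from the δ-lactone A5, would undergo oxidative addition to Pd(PPh3)4, insert carbon monoxide and accept the alkenyl group of the stannane A6 to give A3. A3 is identical with 21 and one demethylation from the target.
- In its favour: the dienone, the most reactive group of the molecule, appears in the last carbon–carbon bond-forming step and never meets a Lewis acid, a π-acid or a base. On this point it is better than the chosen plan, which generates the dienone two operations before the end. Its endgame is equal (the same final demethylation).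
- Against it here: the step closes no ring and sets no stereocentre, so the whole bicycle A5 with four stereocentres and the C1–aryl bond must come from a separate strategy. Lactone-derived ketene acetal triflates hydrolyse easily, direct coupling without CO insertion competes, and the triflate must be formed with strong base in the presence of the coumarin vinylogous ester.
- Comparison: structurally it solves only the side chain, whereas the chosen plan forms the pyran and three stereocentres while carrying the side chain in latent form. Mechanistically it is well understood but demanding on substrate stability. In step economy it can only be judged together with a route to A5, which is not shorter than the chosen cycloaddition.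

Alternative 3: The cut is C4a–C7a, C4–C3 and C3–C1, with later insertion of O2 between C3 and C1. The enyne A8 would undergo Pauson–Khand cyclisation with Co2(CO)8 to the bicyclic enone A7. Baeyer–Villiger oxidation would give the unsaturated lactone, conjugate reduction would set C4a, and the endgame of Alternative 2 would install the side chain.
- In its favour: the cyclisation transfers the (E) geometry of the alkene stereospecifically into the trans H1/H7a relationship. On this point it is better than the chosen plan, where that relationship depends on an exo approach. The allylic C7 methyl on the tether should direct C7a, and two rings and three C–C bonds form in one step.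
- Against it here: the product is a carbocycle, and the oxygen insertion has an uncertain migration preference (C1 versus the alkenyl carbon C4) and competes with enone epoxidation. C1 is α to the ketone and epimerisable. A 1,2-disubstituted alkene bearing a hindered, electron-poor aryl group is a slow partner. Reduction, triflation and carbonylative coupling must still follow.
- Comparison: structurally it gives better control of C1/C7a but the wrong ring atom pattern. Mechanistically it is the most predictable of the three in the ring-forming step and the least predictable in the oxygen insertion. In step economy it is the longest, since it needs the endgame of Alternative 2 in addition.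

Key step: step 12

Assumption: the cis ring fusion and the C1 configuration of 22 are taken to be the thermodynamically preferred arrangement of the bicycle (cyclopentane carbon C5 pseudo-axial, aryl group pseudo-equatorial and trans to C7), so that equilibrating conditions late in the route converge on the target; the three starting materials are taken as purchasable.

## Route

Step 1
Reactants: 1 (S)-β-citronellene [(3S)-3,7-dimethylocta-1,6-diene]
Product: 3 (4S)-4-methylhex-5-enal, via secondary ozonide 2 (not isolated)
Conditions: O3 (1.0 equiv), CH2Cl2, −78 °C; then PPh3, −78 °C to rt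
Reagents that add atoms: ozone, [O-][O+]=O
Why: Ozonolysis with reductive work-up; ozone attacks the electron-rich trisubstituted alkene far faster than the monosubstituted vinyl group, so one equivalent cleaves only the isopropylidene end. The stereocentre is untouched and becomes C7.

Step 2
Reactants: 3 (4S)-4-methylhex-5-enal
Product: 4 (6S)-6-methyl-1-(trimethylsilyl)oct-7-en-1-yn-3-ol (both C3 epimers)
Conditions: Me3SiC≡CH, n-BuLi, THF, −78 °C; then 3, −78 to 0 °C; aq. NH4Cl
Reagents that add atoms: (trimethylsilyl)acetylene, C#C[Si](C)(C)C
Why: 1,2-Addition of lithium (trimethylsilyl)acetylide to the aldehyde forms the C4a–C4 bond. The carbinol epimers do not matter because the centre is oxidised next, and the silyl cap is kept on purpose for steps 4 and 5.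

Step 3
Reactants: 4 (6S)-6-methyl-1-(trimethylsilyl)oct-7-en-1-yn-3-ol
Product: 5 (6S)-6-methyl-1-(trimethylsilyl)oct-7-en-1-yn-3-one
Conditions: Dess–Martin periodinane, NaHCO3, CH2Cl2, 0 °C to rt
Reagents that add atoms: none
Why: Dess–Martin oxidation of a secondary propargylic alcohol to the ynone is mild and buffered and leaves the vinyl group and the C–Si bond alone.

Step 4
Reactants: 5 (6S)-6-methyl-1-(trimethylsilyl)oct-7-en-1-yn-3-one
Product: 6 trimethyl[(6S)-6-methyl-3-methylideneoct-7-en-1-yn-1-yl]silane
Conditions: Ph3PCH3Br, KN(SiMe3)2, THF, 0 °C; then 5, −78 to 0 °C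
Reagents that add atoms: methyltriphenylphosphonium bromide, C[P+](c1ccccc1)(c1ccccc1)c1ccccc1.[Br-]
Why: Wittig methylenation; the non-stabilised ylide attacks the ketone carbonyl, while the silyl cap removes the acidic acetylenic hydrogen and shields the β-carbon from conjugate addition.

Step 5
Reactants: 6 trimethyl[(6S)-6-methyl-3-methylideneoct-7-en-1-yn-1-yl]silane
Product: 7 trimethyl{[(3S)-3-methylcyclopent-1-en-1-yl]ethynyl}silane
Conditions: second-generation Grubbs catalyst (H2IMes)(PCy3)Cl2Ru=CHPh (3 mol%), CH2Cl2 (0.01 M), 40 °C
Reagents that add atoms: none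
Why: Ring-closing metathesis; the catalyst loads on the monosubstituted vinyl group and closes the five-membered ring onto the 1,1-disubstituted alkene with loss of ethene, the silyl-capped alkyne being a poor partner for ene–yne metathesis. The tether fixes the alkene as C7a=C4a next to the untouched C7 centre.

Step 6
Reactants: 7 trimethyl{[(3S)-3-methylcyclopent-1-en-1-yl]ethynyl}silane
Product: 8 (3S)-1-ethynyl-3-methylcyclopent-1-ene
Conditions: K2CO3 (0.2 equiv), MeOH, rt; extraction into pentane/CH2Cl2, used as a dried solution
Reagents that add atoms: none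
Why: Methoxide-catalysed protodesilylation of the alkynylsilane; the volatile enyne is not concentrated to dryness but carried on in solution.

Step 7
Reactants: 8 (3S)-1-ethynyl-3-methylcyclopent-1-ene
Product: 10 (3S)-1-[(1E)-1-iodoprop-1-en-2-yl]-3-methylcyclopent-1-ene, via alkenylalane 9 (not isolated)
Conditions: AlMe3 (2.5 equiv), Cp2ZrCl2 (0.25 equiv), CH2Cl2, 0 °C to rt; then I2, THF, −30 to 0 °C
Reagents that add atoms: trimethylaluminium, C[Al](C)C; iodine, II
Why: Negishi zirconium-catalysed methylalumination adds CH3 and Al syn across the terminal alkyne with CH3 on the internal carbon, so Al ends up trans to the ring. Iodinolysis with retention gives the (E)-iodide and fixes the C3=C4 geometry needed in step 12.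

Step 8
Reactants: 11 2-methylbut-3-yn-2-ol
Product: 12 tert-butyl(dimethyl)[(2-methylbut-3-yn-2-yl)oxy]silane
Conditions: TBSOTf, 2,6-lutidine, CH2Cl2, 0 °C to rt
Reagents that add atoms: tert-butyldimethylsilyl trifluoromethanesulfonate, CC(C)(C)[Si](C)(C)OS(=O)(=O)C(F)(F)F
Why: Silylation of a tertiary propargylic alcohol with the silyl triflate; the hindered silyl ether is a weak Lewis base and is meant to survive chromatography and the Lewis acid of step 12.

Step 9
Reactants: 10 (3S)-1-[(1E)-1-iodoprop-1-en-2-yl]-3-methylcyclopent-1-ene; 12 tert-butyl(dimethyl)[(2-methylbut-3-yn-2-yl)oxy]silane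
Product: 13 tert-butyl(dimethyl){[(5E)-2-methyl-6-[(3S)-3-methylcyclopent-1-en-1-yl]hept-5-en-3-yn-2-yl]oxy}silane
Conditions: PdCl2(PPh3)2 (3 mol%), CuI (6 mol%), Et3N, THF, rt
Reagents that add atoms: none
Why: Sonogashira coupling of an alkenyl iodide with a terminal alkyne proceeds with retention of the alkene geometry; the amine medium harms neither the silyl ether nor the diene.

Step 10
Reactants: 14 4-hydroxy-5-methyl-2H-chromen-2-one (4-hydroxy-5-methylcoumarin)
Product: 16 4-chloro-5-methyl-2-oxo-2H-chromene-3-carbaldehyde, via iminium chloride 15 (not isolated)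
Conditions: POCl3 (3 equiv), DMF, 0 to 60 °C; then ice-water
Reagents that add atoms: N,N-dimethylformamide, CN(C)C=O; phosphoryl chloride, O=P(Cl)(Cl)Cl; water, O
Why: Vilsmeier–Haack reaction on the enolised 1,3-dicarbonyl system; C3 is formylated through the iminium salt and the activated 4-hydroxyl is exchanged for chloride, and hydrolysis releases the aldehyde.

Step 11
Reactants: 16 4-chloro-5-methyl-2-oxo-2H-chromene-3-carbaldehyde
Product: 17 4-methoxy-5-methyl-2-oxo-2H-chromene-3-carbaldehyde
Conditions: NaOMe (1.0 equiv), MeOH/THF, −40 to 0 °C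
Reagents that add atoms: sodium methoxide, C[O-].[Na+]
Why: Addition–elimination at C4 of a vinylogous acid chloride activated by the formyl and lactone carbonyl groups; one equivalent at low temperature keeps the lactone closed.

Step 12
Reactants: 17 4-methoxy-5-methyl-2-oxo-2H-chromene-3-carbaldehyde; 13 tert-butyl(dimethyl){[(5E)-2-methyl-6-[(3S)-3-methylcyclopent-1-en-1-yl]hept-5-en-3-yn-2-yl]oxy}silane
Product: 18 3-[(1R,3S,7S,7aR)-3-(3-{[tert-butyl(dimethyl)silyl]oxy}-3-methylbut-1-yn-1-yl)-4,7-dimethyl-1,3,5,6,7,7a-hexahydrocyclopenta[c]pyran-1-yl]-4-methoxy-5-methyl-2H-chromen-2-one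
Conditions: Me2AlCl (2.0 equiv), CH2Cl2, −78 to −40 °C; Et3N, then aq. potassium sodium tartrate
Reagents that add atoms: none
Why: Two equivalents of Me2AlCl should turn 17 into a cationic aluminium chelate spanning the formyl and lactone carbonyl oxygens, which lowers the C=O LUMO while the Al–CH3 groups scavenge adventitious acid that could ionise the propargylic silyl ether. The closest known reaction type is the Lewis-acid-promoted oxa-Diels–Alder reaction of aldehydes with alkyl-substituted 1,3-dienes, here of normal electron demand with an asynchronous transition state in which C1–C7a bonding runs ahead of O2–C3. The dihydropyran ring is closed by the [4+2] event itself, suprafacially on both partners (in the stepwise limit, by capture of the C4a–C4–C3 allyl cation at C3 by the aluminium alkoxide, a six-membered closure). The formyl carbon should bond to C7a because this terminus is remote from the conjugating alkynyl group and leaves the developing positive charge on the tertiary C4a and the alkyne-stabilised C3. C7a is set by the C7 stereocentre: the heterodienophile adds to the diene face opposite the C7 methyl, so C1 and CH3 end up trans on the cyclopentane. C1 is set by exo placement of the coumarinyl group: chelation holds the metal on the aryl side of the C=O, and the endo arrangement would push the out-of-plane Al–CH3 groups and the peri-methylated coumarin under the C4 methyl and the C5 methylene, hence H1 trans to H7a. C3 follows from the (E) geometry of C3=C4 (alkynyl outside) and is erased in step 14. Chemoselectivity for C=O over the coumarin C3=C4 bond rests on that alkene being tetrasubstituted and donor-substituted, and cycloaddition is favoured over the ene pathway by the s-cis-accessible 2,3-dialkyl diene and the cation-stabilising alkynyl terminus.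

Step 13
Reactants: 18 3-[(1R,3S,7S,7aR)-3-(3-{[tert-butyl(dimethyl)silyl]oxy}-3-methylbut-1-yn-1-yl)-4,7-dimethyl-1,3,5,6,7,7a-hexahydrocyclopenta[c]pyran-1-yl]-4-methoxy-5-methyl-2H-chromen-2-one
Product: 19 3-[(1R,3S,7S,7aR)-3-(3-hydroxy-3-methylbut-1-yn-1-yl)-4,7-dimethyl-1,3,5,6,7,7a-hexahydrocyclopenta[c]pyran-1-yl]-4-methoxy-5-methyl-2H-chromen-2-one
Conditions: Bu4NF (1.5 equiv), THF, 0 °C to rt; aq. NH4Cl
Reagents that add atoms: none
Why: Fluoride cleaves the Si–O bond; nothing else in 18 is fluoride-labile at room temperature and no stereocentre is touched.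

Step 14
Reactants: 19 3-[(1R,3S,7S,7aR)-3-(3-hydroxy-3-methylbut-1-yn-1-yl)-4,7-dimethyl-1,3,5,6,7,7a-hexahydrocyclopenta[c]pyran-1-yl]-4-methoxy-5-methyl-2H-chromen-2-one
Product: 21 3-[(1R,4aS,7S,7aR)-4,7-dimethyl-3-(3-methylbut-2-enoyl)-1,4a,5,6,7,7a-hexahydrocyclopenta[c]pyran-1-yl]-4-methoxy-5-methyl-2H-chromen-2-one, via β,γ-unsaturated ketone 20 (not isolated)
Conditions: Ph3PAuNTf2 (2 mol%), MeOH (2 equiv), wet toluene, rt; then DBU (1.5 equiv), rt to 40 °C
Reagents that add atoms: water, O (supplies the ketone oxygen; the tertiary hydroxyl leaves as water)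
Why: Gold-catalysed Meyer–Schuster rearrangement: the π-acid activates the alkyne, oxygen is delivered to the alkyne carbon remote from the tertiary hydroxyl, which leaves as water, and the allenol tautomerises to the 3-methylbut-2-enoyl ketone 20. DBU then removes the doubly activated C3–H and the extended enolate is reprotonated at C4a, which moves the alkene into conjugation as the 2-alkoxy enone. Because H4a stays γ-acidic, the ring fusion equilibrates to the cis arrangement (4aS), in which C5 is pseudo-axial and avoids the C4 methyl.

Step 15
Reactants: 21 3-[(1R,4aS,7S,7aR)-4,7-dimethyl-3-(3-methylbut-2-enoyl)-1,4a,5,6,7,7a-hexahydrocyclopenta[c]pyran-1-yl]-4-methoxy-5-methyl-2H-chromen-2-one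
Product: 22 4-hydroxy-5-methyl-3-[(1R,4aS,7S,7aR)-4,7-dimethyl-3-(3-methylbut-2-enoyl)-1,4a,5,6,7,7a-hexahydrocyclopenta[c]pyran-1-yl]-2H-chromen-2-one (target)
Conditions: LiI (6 equiv), EtOAc, 70 °C, dark; then 0.5 M HCl
Reagents that add atoms: none
Why: SN2 dealkylation of a vinylogous methyl ester by iodide with lithium assistance; the leaving group is the stabilised coumarin-4-olate, comparable to a carboxylate. Iodide is too weak a base to touch H4a and too poor a conjugate donor to add irreversibly to the β,β-disubstituted enone.

## Compound list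

1 | (S)-β-citronellene, (3S)-3,7-dimethylocta-1,6-diene | C=C[C@@H](C)CCC=C(C)C | starting material
2 | 3,3-dimethyl-5-[(3S)-3-methylpent-4-en-1-yl]-1,2,4-trioxolane (secondary ozonide, both ring epimers) | C=C[C@@H](C)CCC1OOC(C)(C)O1 | intermediate (not isolated)
3 | (4S)-4-methylhex-5-enal | C=C[C@@H](C)CCC=O | intermediate
4 | (6S)-6-methyl-1-(trimethylsilyl)oct-7-en-1-yn-3-ol (C3 epimers) | C=C[C@@H](C)CCC(O)C#C[Si](C)(C)C | intermediate
5 | (6S)-6-methyl-1-(trimethylsilyl)oct-7-en-1-yn-3-one | C=C[C@@H](C)CCC(=O)C#C[Si](C)(C)C | intermediate
6 | trimethyl[(6S)-6-methyl-3-methylideneoct-7-en-1-yn-1-yl]silane | C=C[C@@H](C)CCC(=C)C#C[Si](C)(C)C | intermediate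
7 | trimethyl{[(3S)-3-methylcyclopent-1-en-1-yl]ethynyl}silane | C[Si](C)(C)C#CC1=C[C@@H](C)CC1 | intermediate
8 | (3S)-1-ethynyl-3-methylcyclopent-1-ene | C#CC1=C[C@@H](C)CC1 | intermediate
9 | dimethyl{(1E)-2-[(3S)-3-methylcyclopent-1-en-1-yl]prop-1-en-1-yl}alumane | C[Al](C)/C=C(C)/C1=C[C@@H](C)CC1 | intermediate (not isolated)
10 | (3S)-1-[(1E)-1-iodoprop-1-en-2-yl]-3-methylcyclopent-1-ene | I/C=C(C)/C1=C[C@@H](C)CC1 | intermediate
11 | 2-methylbut-3-yn-2-ol | CC(C)(O)C#C | starting material
12 | tert-butyl(dimethyl)[(2-methylbut-3-yn-2-yl)oxy]silane | CC(C)(C)[Si](C)(C)OC(C)(C)C#C | intermediate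
13 | tert-butyl(dimethyl){[(5E)-2-methyl-6-[(3S)-3-methylcyclopent-1-en-1-yl]hept-5-en-3-yn-2-yl]oxy}silane | CC(C)(C)[Si](C)(C)OC(C)(C)C#C/C=C(C)/C1=C[C@@H](C)CC1 | intermediate
14 | 4-hydroxy-5-methyl-2H-chromen-2-one | Cc1cccc2oc(=O)cc(O)c12 | starting material
15 | N-[(4-chloro-5-methyl-2-oxo-2H-chromen-3-yl)methylidene]-N-methylmethanaminium chloride | C[N+](C)=Cc1c(Cl)c2c(C)cccc2oc1=O.[Cl-] | intermediate (not isolated)
16 | 4-chloro-5-methyl-2-oxo-2H-chromene-3-carbaldehyde | O=Cc1c(Cl)c2c(C)cccc2oc1=O | intermediate
17 | 4-methoxy-5-methyl-2-oxo-2H-chromene-3-carbaldehyde | O=Cc1c(OC)c2c(C)cccc2oc1=O | intermediate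
18 | 3-[(1R,3S,7S,7aR)-3-(3-{[tert-butyl(dimethyl)silyl]oxy}-3-methylbut-1-yn-1-yl)-4,7-dimethyl-1,3,5,6,7,7a-hexahydrocyclopenta[c]pyran-1-yl]-4-methoxy-5-methyl-2H-chromen-2-one | CC(C)(C)[Si](C)(C)OC(C)(C)C#C[C@@H]1O[C@@H](c2c(OC)c3c(C)cccc3oc2=O)[C@@H]2[C@@H](C)CCC2=C1C | intermediate
19 | 3-[(1R,3S,7S,7aR)-3-(3-hydroxy-3-methylbut-1-yn-1-yl)-4,7-dimethyl-1,3,5,6,7,7a-hexahydrocyclopenta[c]pyran-1-yl]-4-methoxy-5-methyl-2H-chromen-2-one | CC(C)(O)C#C[C@@H]1O[C@@H](c2c(OC)c3c(C)cccc3oc2=O)[C@@H]2[C@@H](C)CCC2=C1C | intermediate
20 | 3-[(1R,3R,7S,7aR)-4,7-dimethyl-3-(3-methylbut-2-enoyl)-1,3,5,6,7,7a-hexahydrocyclopenta[c]pyran-1-yl]-4-methoxy-5-methyl-2H-chromen-2-one (C3 labile) | CC(C)=CC(=O)[C@@H]1O[C@@H](c2c(OC)c3c(C)cccc3oc2=O)[C@@H]2[C@@H](C)CCC2=C1C | intermediate (not isolated)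
21 | 3-[(1R,4aS,7S,7aR)-4,7-dimethyl-3-(3-methylbut-2-enoyl)-1,4a,5,6,7,7a-hexahydrocyclopenta[c]pyran-1-yl]-4-methoxy-5-methyl-2H-chromen-2-one | CC(C)=CC(=O)C1=C(C)[C@H]2CC[C@H](C)[C@H]2[C@H](c2c(OC)c3c(C)cccc3oc2=O)O1 | intermediate
22 | 4-hydroxy-5-methyl-3-[(1R,4aS,7S,7aR)-4,7-dimethyl-3-(3-methylbut-2-enoyl)-1,4a,5,6,7,7a-hexahydrocyclopenta[c]pyran-1-yl]-2H-chromen-2-one | CC(C)=CC(=O)C1=C(C)[C@H]2CC[C@H](C)[C@H]2[C@H](c2c(O)c3c(C)cccc3oc2=O)O1 | target

## Step count and least certain steps

Total step count: 15. Longest linear sequence: 12 steps (steps 1–7, 9, 12–15, from 1).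

Step 12 (key step). The most likely failure is poor exo selectivity: the flat coumarin could stack under the diene (endo) and outweigh the steric argument, giving the C1 epimer. Lewis-acid-induced ene reaction at the allylic hydrogens or ionisation of the cycloadduct at C1–O2 could further erode the result. The fallback gives up kinetic control of C1 and corrects it thermodynamically at the end. It sets out from 13 and 17: the cycloaddition is run for conversion and the C1-epimeric cycloadduct F1 is carried through the same operations. Bu4NF gives the C1-epimeric alcohol F2. Ph3PAuNTf2 followed by DBU gives the C1-epimeric conjugated methyl ether F4 by way of the C1-epimeric β,γ-unsaturated ketone F3 (not isolated). LiI gives the C1-epimeric hydroxycoumarin F5. Treatment of F5 with DBU in MeCN at 40–60 °C should let the coumarin-4-olate expel O2 as the enolate of the 1,2-diketone, giving the ring-opened 3-alkylidenechromane-2,4-dione F6 (not isolated). F6 re-closes by oxa-Michael addition, and the equilibrium should favour the epimer with the aryl group pseudo-equatorial and trans to C7. The fallback comes back to the route at 22.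

Step 14. The activated substrate may be diverted into ionisation of the ring C3–O2 bond, which is both allylic and propargylic, or into Rupe-type dehydration of the tertiary alcohol, instead of the 1,3-transposition at the carbinol end. The fallback makes the oxygen transfer intramolecular. From 19, Ac2O/Et3N/DMAP gives the tertiary propargylic acetate F7. Ph3PAuNTf2 in CH2Cl2 then triggers the [3,3]-acyloxy shift, in which the ester carbonyl oxygen attacks the activated alkyne carbon next to C3, to give the allenyl acetate F8; the ring ether cannot take part in this shift. K2CO3 in MeOH cleaves the enol ester to 20, which isomerises under the same basic conditions. The fallback comes back to the route at 21.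

Step 15. The SN2 displacement at the methyl group of the hindered, twisted vinylogous ester may be sluggish; the temperatures then required would allow reversible halide addition to the dienone, opening of the pyran or slow decomposition to compete. The fallback moves the demethylation to a stage without a Michael acceptor. From 18, NaSEt in DMF at 50–60 °C gives the 4-hydroxycoumarin cycloadduct F9. Bu4NF gives the diol F10. Ph3PAuNTf2 followed by DBU (2.5 equiv, the first equivalent being consumed by the acidic hydroxyl) gives the target by way of the β,γ-unsaturated ketone F11 (not isolated). The fallback comes back to the route at 22.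

Step 5. The catalyst may be sequestered by the conjugated silylalkyne (ene–yne metathesis), or turnover at the conjugated 1,1-disubstituted alkene may be slow, leading to oligomerisation through the vinyl group. The fallback moves the ring closure to the end of the fragment synthesis, where the only alkyne is internal and flanked by a quaternary carbon. From 6, K2CO3/MeOH gives the terminal enyne F12. Methylalumination (AlMe3, Cp2ZrCl2) gives the alkenylalane F13 (not isolated), and iodinolysis gives the acyclic (E)-iodide F14. Sonogashira coupling with 12 gives the acyclic trienyne F15, and ring-closing metathesis with the same catalyst closes the cyclopentene. The fallback comes back to the route at 13.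

## Further compounds

F1 | step 12 | 3-[(1S,3S,7S,7aR)-3-(3-{[tert-butyl(dimethyl)silyl]oxy}-3-methylbut-1-yn-1-yl)-4,7-dimethyl-1,3,5,6,7,7a-hexahydrocyclopenta[c]pyran-1-yl]-4-methoxy-5-methyl-2H-chromen-2-one (C1 epimer of 18) | CC(C)(C)[Si](C)(C)OC(C)(C)C#C[C@@H]1O[C@H](c2c(OC)c3c(C)cccc3oc2=O)[C@@H]2[C@@H](C)CCC2=C1C
F2 | step 12 | 3-[(1S,3S,7S,7aR)-3-(3-hydroxy-3-methylbut-1-yn-1-yl)-4,7-dimethyl-1,3,5,6,7,7a-hexahydrocyclopenta[c]pyran-1-yl]-4-methoxy-5-methyl-2H-chromen-2-one (C1 epimer of 19) | CC(C)(O)C#C[C@@H]1O[C@H](c2c(OC)c3c(C)cccc3oc2=O)[C@@H]2[C@@H](C)CCC2=C1C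
F3 | step 12 | 3-[(1S,3R,7S,7aR)-4,7-dimethyl-3-(3-methylbut-2-enoyl)-1,3,5,6,7,7a-hexahydrocyclopenta[c]pyran-1-yl]-4-methoxy-5-methyl-2H-chromen-2-one (C1 epimer of 20) | CC(C)=CC(=O)[C@@H]1O[C@H](c2c(OC)c3c(C)cccc3oc2=O)[C@@H]2[C@@H](C)CCC2=C1C
F4 | step 12 | 3-[(1S,4aS,7S,7aR)-4,7-dimethyl-3-(3-methylbut-2-enoyl)-1,4a,5,6,7,7a-hexahydrocyclopenta[c]pyran-1-yl]-4-methoxy-5-methyl-2H-chromen-2-one (C1 epimer of 21) | CC(C)=CC(=O)C1=C(C)[C@H]2CC[C@H](C)[C@H]2[C@@H](c2c(OC)c3c(C)cccc3oc2=O)O1
F5 | step 12 | 4-hydroxy-5-methyl-3-[(1S,4aS,7S,7aR)-4,7-dimethyl-3-(3-methylbut-2-enoyl)-1,4a,5,6,7,7a-hexahydrocyclopenta[c]pyran-1-yl]-2H-chromen-2-one (C1 epimer of 22) | CC(C)=CC(=O)C1=C(C)[C@H]2CC[C@H](C)[C@H]2[C@@H](c2c(O)c3c(C)cccc3oc2=O)O1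
F6 | step 12 | 3-{[2-(3-hydroxy-6-methyl-4-oxohepta-2,5-dien-2-yl)-5-methylcyclopentyl]methylidene}-5-methylchromane-2,4-dione (ring-opened form, cyclopentane centres as in 22) | CC(C)=CC(=O)C(O)=C(C)[C@H]1CC[C@H](C)[C@H]1C=C1C(=O)Oc2cccc(C)c2C1=O
F7 | step 14 | 4-[(1R,3S,7S,7aR)-1-(4-methoxy-5-methyl-2-oxo-2H-chromen-3-yl)-4,7-dimethyl-1,3,5,6,7,7a-hexahydrocyclopenta[c]pyran-3-yl]-2-methylbut-3-yn-2-yl acetate | CC(=O)OC(C)(C)C#C[C@@H]1O[C@@H](c2c(OC)c3c(C)cccc3oc2=O)[C@@H]2[C@@H](C)CCC2=C1C
F8 | step 14 | 1-[1-(4-methoxy-5-methyl-2-oxo-2H-chromen-3-yl)-4,7-dimethyl-1,3,5,6,7,7a-hexahydrocyclopenta[c]pyran-3-yl]-3-methylbuta-1,2-dien-1-yl acetate (ring centres as in 19) | CC(C)=C=C(OC(C)=O)[C@@H]1O[C@@H](c2c(OC)c3c(C)cccc3oc2=O)[C@@H]2[C@@H](C)CCC2=C1C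
F9 | step 15 | 3-[(1R,3S,7S,7aR)-3-(3-{[tert-butyl(dimethyl)silyl]oxy}-3-methylbut-1-yn-1-yl)-4,7-dimethyl-1,3,5,6,7,7a-hexahydrocyclopenta[c]pyran-1-yl]-4-hydroxy-5-methyl-2H-chromen-2-one | CC(C)(C)[Si](C)(C)OC(C)(C)C#C[C@@H]1O[C@@H](c2c(O)c3c(C)cccc3oc2=O)[C@@H]2[C@@H](C)CCC2=C1C
F10 | step 15 | 4-hydroxy-3-[(1R,3S,7S,7aR)-3-(3-hydroxy-3-methylbut-1-yn-1-yl)-4,7-dimethyl-1,3,5,6,7,7a-hexahydrocyclopenta[c]pyran-1-yl]-5-methyl-2H-chromen-2-one | CC(C)(O)C#C[C@@H]1O[C@@H](c2c(O)c3c(C)cccc3oc2=O)[C@@H]2[C@@H](C)CCC2=C1C
F11 | step 15 | 4-hydroxy-5-methyl-3-[(1R,3R,7S,7aR)-4,7-dimethyl-3-(3-methylbut-2-enoyl)-1,3,5,6,7,7a-hexahydrocyclopenta[c]pyran-1-yl]-2H-chromen-2-one | CC(C)=CC(=O)[C@@H]1O[C@@H](c2c(O)c3c(C)cccc3oc2=O)[C@@H]2[C@@H](C)CCC2=C1C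
F12 | step 5 | (3S)-3-methyl-6-methylideneoct-1-en-7-yne | C=C[C@@H](C)CCC(=C)C#C
F13 | step 5 | [(1E,6S)-2,6-dimethyl-3-methylideneocta-1,7-dien-1-yl]dimethylalumane | C=C[C@@H](C)CCC(=C)/C(C)=C/[Al](C)C
F14 | step 5 | (1E,6S)-1-iodo-2,6-dimethyl-3-methylideneocta-1,7-diene | C=C[C@@H](C)CCC(=C)/C(C)=C/I
F15 | step 5 | tert-butyl{[(5E,10S)-2,6,10-trimethyl-7-methylidenedodeca-5,11-dien-3-yn-2-yl]oxy}dimethylsilane | C=C[C@@H](C)CCC(=C)/C(C)=C/C#CC(C)(C)O[Si](C)(C)C(C)(C)C
A1 | alternative 1 | methyl 2-[7-(4-methoxy-5-methyl-2-oxo-2H-chromen-3-yl)-2,6-dimethylbicyclo[3.2.0]heptan-6-yl]-2-oxoacetate (cis-fused photoadduct) | COC(=O)C(=O)[C@]1(C)[C@H]2CC[C@H](C)[C@H]2[C@@H]1c1c(OC)c2c(C)cccc2oc1=O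
A2 | alternative 1 | methyl (3E,7S,8E)-9-(4-methoxy-5-methyl-2-oxo-2H-chromen-3-yl)-3,7-dimethyl-2-oxonona-3,8-dienoate | COC(=O)C(=O)/C(C)=C/CC[C@H](C)/C=C/c1c(OC)c2c(C)cccc2oc1=O
A3 | alternative 2 | 3-[(1R,4aS,7S,7aR)-4,7-dimethyl-3-(3-methylbut-2-enoyl)-1,4a,5,6,7,7a-hexahydrocyclopenta[c]pyran-1-yl]-4-methoxy-5-methyl-2H-chromen-2-one (identical with 21) | CC(C)=CC(=O)C1=C(C)[C@H]2CC[C@H](C)[C@H]2[C@H](c2c(OC)c3c(C)cccc3oc2=O)O1
A4 | alternative 2 | (1R,4aS,7S,7aR)-1-(4-methoxy-5-methyl-2-oxo-2H-chromen-3-yl)-4,7-dimethyl-1,4a,5,6,7,7a-hexahydrocyclopenta[c]pyran-3-yl trifluoromethanesulfonate | O=S(=O)(OC1=C(C)[C@H]2CC[C@H](C)[C@H]2[C@H](c2c(OC)c3c(C)cccc3oc2=O)O1)C(F)(F)F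
A5 | alternative 2 | (1R,4aS,7S,7aR)-1-(4-methoxy-5-methyl-2-oxo-2H-chromen-3-yl)-4,7-dimethylhexahydrocyclopenta[c]pyran-3(1H)-one (C4 epimers) | O=C1C(C)[C@H]2CC[C@H](C)[C@H]2[C@H](c2c(OC)c3c(C)cccc3oc2=O)O1
A6 | alternative 2 | tributyl(2-methylprop-1-en-1-yl)stannane | CCCC[Sn](CCCC)(CCCC)C=C(C)C
A7 | alternative 3 | 1-(4-methoxy-5-methyl-2-oxo-2H-chromen-3-yl)-3,6-dimethyl-4,5,6,6a-tetrahydropentalen-2(1H)-one (Pauson–Khand enone) | CC1=C2CC[C@H](C)[C@H]2[C@H](c2c(OC)c3c(C)cccc3oc2=O)C1=O
A8 | alternative 3 | 4-methoxy-5-methyl-3-[(1E,3S)-3-methyloct-1-en-6-yn-1-yl]-2H-chromen-2-one | CC#CCC[C@H](C)/C=C/c1c(OC)c2c(C)cccc2oc1=O
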